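**Retrosynthetic overview**
1. Target 26 ⇐ chroman 24 carrying ring B as its hydroquinone dibenzyl ether: hydrogenolysis and aerobic oxidation come last.
2. 24 ⇐ acetate-masked diarylpropanol 20: the pyran ring, the only ring built, is closed at O1–C8a by oxidative dearomatisation of ring A, intramolecular oxa-Michael addition and eliminative rearomatisation.
3. Structural feature used: ring A without O1 (C4a, C5-H, C6-OMe, C7-OH, C8-OMe, C8a) is a 4-hydroxy-3,5-dimethoxyphenyl group, symmetric about the C4a–C7 axis. C5 and C8a are equivalent until one is etherified, and the C7 hydroxyl never has to be told apart from the C6 and C8 methoxy groups.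
4. 20 ⇐ Evans alkylation of the ring B arylacetyl oxazolidinone 16 with the ring A benzyl bromide 4 (sets C3 as S), then LiBH4 (gives the C2 carbinol).
5. 16 ⇐ 2,3-dimethoxyphenol (quinone, reductive benzylation, bromination, malonate arylation); 4 ⇐ syringaldehyde. Rings A and B are bought preformed.

Key step: step 14

Remark on stereochemistry: CIP analysis of the target SMILES gives S at C3 (C2 > quinone carbon > C4 > H). The same spatial arrangement is S in every intermediate from 17 onward.

Remark on the key-step precursor: a free CH2OH three atoms away from the para carbon of the phenol would close a five-membered spiro ether there on oxidation (the usual fate of 3-(4-hydroxyaryl)propan-1-ols). Acid rearrangement of that spiro dienone would lead to the wrong chroman. The alcohol is therefore carried into the oxidation as its acetate and released in the same flask, after methanol has captured ring A as the quinone monoketal.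

**Route**

Step 1
Reactants: 1 syringaldehyde
Product: 2 3,5-dimethoxy-4-[(triisopropylsilyl)oxy]benzaldehyde
Conditions: TIPSCl, imidazole, DMF, rt to 40 °C
Reagents that add atoms: triisopropylsilyl chloride CC(C)[Si](Cl)(C(C)C)C(C)C
Why: Silylation of the phenol gives a base-stable ether that is orthogonal to benzyl ethers and to an acetate, and the aldehyde is inert to these conditions.

Step 2
Reactants: 2 3,5-dimethoxy-4-[(triisopropylsilyl)oxy]benzaldehyde
Product: 3 {3,5-dimethoxy-4-[(triisopropylsilyl)oxy]phenyl}methanol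
Conditions: NaBH4, MeOH/THF, 0 °C
Reagents that add atoms: none
Why: Borohydride reduction of an aryl aldehyde to the benzyl alcohol leaves the aryl silyl ether untouched.

Step 3
Reactants: 3 {3,5-dimethoxy-4-[(triisopropylsilyl)oxy]phenyl}methanol
Product: 4 [4-(bromomethyl)-2,6-dimethoxyphenoxy]triisopropylsilane
Conditions: CBr4, PPh3, CH2Cl2, 0 °C
Reagents that add atoms: tetrabromomethane BrC(Br)(Br)Br
Why: Appel bromination converts the benzylic alcohol to the bromide under neutral conditions that spare the silyl ether; the bromide is used promptly.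

Step 4
Reactants: 5 2,3-dimethoxyphenol
Product: 6 2,3-dimethoxy-1,4-benzoquinone
Conditions: Fremy's salt (KO3S)2NO, KH2PO4, H2O/acetone, rt
Reagents that add atoms: potassium nitrosodisulfonate [K+].[K+].[O-]S(=O)(=O)N([O])S([O-])(=O)=O
Why: Teuber oxidation of a phenol with a free para position delivers the para-quinone and installs the second oxygen of ring B.

Step 5
Reactants: 6 2,3-dimethoxy-1,4-benzoquinone
Product: 8 1,4-bis(benzyloxy)-2,3-dimethoxybenzene, via 2,3-dimethoxybenzene-1,4-diol 7 (not isolated)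
Conditions: Na2S2O4, EtOAc/H2O, rt; organic phase concentrated under N2; then BnBr, K2CO3, DMF, 60 °C
Reagents that add atoms: benzyl bromide BrCc1ccccc1
Why: Dithionite reduction to the hydroquinone followed by double Williamson etherification stores the quinone as a bis(benzyl ether) that is released only by hydrogenolysis at the end.

Step 6
Reactants: 8 1,4-bis(benzyloxy)-2,3-dimethoxybenzene
Product: 9 1,4-bis(benzyloxy)-5-bromo-2,3-dimethoxybenzene
Conditions: NBS (1.05 equiv), dry MeCN, 0 °C to rt, dark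
Reagents that add atoms: N-bromosuccinimide O=C1CCC(=O)N1Br
Why: Electrophilic aromatic bromination of the tetraalkoxybenzene has only one kind of free position (the two CH carbons are equivalent), and the first bromine deactivates the ring toward a second.

Step 7
Reactants: 9 1,4-bis(benzyloxy)-5-bromo-2,3-dimethoxybenzene; 10 diethyl malonate
Product: 11 diethyl 2-[2,5-bis(benzyloxy)-3,4-dimethoxyphenyl]malonate
Conditions: Pd(OAc)2 (cat.), P(t-Bu)3·HBF4 (cat.), K3PO4, toluene, 100 °C
Reagents that add atoms: none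
Why: Palladium-catalysed α-arylation of a malonate enolate with a bulky electron-rich phosphine tolerates electron-rich, mono-ortho-substituted aryl bromides and attaches the two-carbon acid unit.

Step 8
Reactants: 11 diethyl 2-[2,5-bis(benzyloxy)-3,4-dimethoxyphenyl]malonate
Product: 13 2-[2,5-bis(benzyloxy)-3,4-dimethoxyphenyl]acetic acid, via 2-[2,5-bis(benzyloxy)-3,4-dimethoxyphenyl]malonic acid 12 (not isolated)
Conditions: NaOH, EtOH/H2O, reflux; HCl to pH 2, extraction; then toluene, 100 °C
Reagents that add atoms: sodium hydroxide [Na+].[OH-]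
Why: Saponification followed by thermal decarboxylation of the arylmalonic acid gives the arylacetic acid, and aryl benzyl ethers survive both base and brief dilute acid.

Step 9
Reactants: 13 2-[2,5-bis(benzyloxy)-3,4-dimethoxyphenyl]acetic acid; 14 (S)-4-benzyloxazolidin-2-one
Product: 16 (S)-4-benzyl-3-{2-[2,5-bis(benzyloxy)-3,4-dimethoxyphenyl]acetyl}oxazolidin-2-one, via 2-[2,5-bis(benzyloxy)-3,4-dimethoxyphenyl]acetic pivalic anhydride 15 (not isolated)
Conditions: PivCl, Et3N, THF, −20 °C; then 14, LiCl, −20 °C to rt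
Reagents that add atoms: none
Why: N-acylation of the oxazolidinone through the mixed pivalic anhydride proceeds at the less hindered arylacetyl carbonyl and is the standard one-flask preparation of Evans imides.

Step 10
Reactants: 16 (S)-4-benzyl-3-{2-[2,5-bis(benzyloxy)-3,4-dimethoxyphenyl]acetyl}oxazolidin-2-one; 4 [4-(bromomethyl)-2,6-dimethoxyphenoxy]triisopropylsilane
Product: 17 (S)-4-benzyl-3-{(S)-2-[2,5-bis(benzyloxy)-3,4-dimethoxyphenyl]-3-[3,5-dimethoxy-4-(triisopropylsilyloxy)phenyl]propanoyl}oxazolidin-2-one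
Conditions: NaN(SiMe3)2, THF, −78 °C; then 4, −78 to −30 °C; AcOH quench at low temperature
Reagents that add atoms: none
Why: In this Evans asymmetric alkylation the chelated sodium Z-enolate is shielded on one face by the C4 benzyl group of the (S)-auxiliary, so the benzylic bromide enters from the other face and sets the future C3 as S, which is the sense of the textbook propionimide benzylation with the CIP ranks of the two carbon substituents exchanged.

Step 11
Reactants: 17 (S)-4-benzyl-3-{(S)-2-[2,5-bis(benzyloxy)-3,4-dimethoxyphenyl]-3-[3,5-dimethoxy-4-(triisopropylsilyloxy)phenyl]propanoyl}oxazolidin-2-one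
Product: 18 (S)-2-[2,5-bis(benzyloxy)-3,4-dimethoxyphenyl]-3-[3,5-dimethoxy-4-(triisopropylsilyloxy)phenyl]propan-1-ol
Conditions: LiBH4, THF, MeOH (1 equiv), 0 °C
Reagents that add atoms: none
Why: Reductive cleavage of the imide with LiBH4 gives the primary alcohol and the recoverable auxiliary under non-basic conditions that do not epimerise the α-aryl centre.

Step 12
Reactants: 18 (S)-2-[2,5-bis(benzyloxy)-3,4-dimethoxyphenyl]-3-[3,5-dimethoxy-4-(triisopropylsilyloxy)phenyl]propan-1-ol
Product: 19 (S)-2-[2,5-bis(benzyloxy)-3,4-dimethoxyphenyl]-3-[3,5-dimethoxy-4-(triisopropylsilyloxy)phenyl]propyl acetate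
Conditions: Ac2O, pyridine, DMAP (cat.), CH2Cl2, rt
Reagents that add atoms: acetic anhydride CC(=O)OC(C)=O
Why: Acetylation of the only free hydroxyl masks the alcohol so that it cannot attack the para carbon of ring A during the later phenol oxidation.

Step 13
Reactants: 19 (S)-2-[2,5-bis(benzyloxy)-3,4-dimethoxyphenyl]-3-[3,5-dimethoxy-4-(triisopropylsilyloxy)phenyl]propyl acetate
Product: 20 (S)-2-[2,5-bis(benzyloxy)-3,4-dimethoxyphenyl]-3-(4-hydroxy-3,5-dimethoxyphenyl)propyl acetate
Conditions: n-Bu4NF, AcOH (1.2 equiv), THF, 0 °C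
Reagents that add atoms: none
Why: Fluoride cleaves the aryl silyl ether selectively, and the acetic acid buffer keeps the liberated phenoxide from transferring or cleaving the primary acetate.

Step 14
Reactants: 20 (S)-2-[2,5-bis(benzyloxy)-3,4-dimethoxyphenyl]-3-(4-hydroxy-3,5-dimethoxyphenyl)propyl acetate
Product: 24 (S)-3-[2,5-bis(benzyloxy)-3,4-dimethoxyphenyl]-6,8-dimethoxychroman-7-ol, via quinone monoketal acetate 21 (not isolated), via quinone monoketal alcohol 22 (not isolated), via bicyclic enone adduct 23 (not isolated)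
Conditions: PhI(OAc)2 (1.0 equiv), MeOH (0.01 M), −20 °C; then NaOMe (4 equiv), 0 °C to rt; then TsOH·H2O to pH 2, rt
Reagents that add atoms: methanol CO (supplies one of the two methoxy groups on the ketal carbon, of which one is kept at C8)
Why: PhI(OAc)2 oxidises the only free phenol (ring A) by two electrons and methanol captures the phenoxonium ion at an ortho carbon bearing OMe, giving the o-quinone monoketal 21 as in masked o-benzoquinone chemistry, while the acetate prevents five-membered spiro ether formation at the para carbon. Methoxide then removes the acetate (22) and the alkoxide adds to the ring carbon next to the side chain in an intramolecular oxa-Michael reaction, drawn as 1,6-addition to the δ-carbon of the linear dienone, which closes the pyran 6-endo-trig and forms the O1–C8a bond (23). Acid ionises the ketal of the dienol form to an arenium ion that loses the C8a proton, so methanol is expelled and ring A is aromatic again with the C7 hydroxyl free; the closest known reaction type is conjugate addition of heteronucleophiles to quinone monoketals or quinols followed by eliminative rearomatisation. Addition at the other flank of the side chain (β-carbon, 6-exo-trig) or methanol capture at the para carbon would converge on the same chroman because ring A without O1 is symmetric about the C4a–C7 axis, so no regiocontrol is required. No lasting stereocentre is created: the sp3 centres at C4a and C8a disappear on aromatisation, and C3, set in step 10, carries no acidic hydrogen and takes no part. The selectivity needed is oxidation of ring A only, secured by ring B being fully etherified, and suppression of bimolecular Diels–Alder dimerisation of 21, addressed by high dilution and low temperature.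

Step 15
Reactants: 24 (S)-3-[2,5-bis(benzyloxy)-3,4-dimethoxyphenyl]-6,8-dimethoxychroman-7-ol
Product: 26 5-[(S)-7-hydroxy-6,8-dimethoxychroman-3-yl]-2,3-dimethoxy-1,4-benzoquinone (target), via 2,3-dimethoxy-5-[(S)-7-hydroxy-6,8-dimethoxychroman-3-yl]benzene-1,4-diol 25 (not isolated)
Conditions: H2 (1 atm), 10% Pd/C, EtOAc, rt; N2 purge; then air, rt, same flask; filtration
Reagents that add atoms: none
Why: Hydrogenolysis of the two aryl benzyl ethers frees the tetraoxygenated hydroquinone, which should autoxidise (assisted by Pd/C) to the quinone far more readily than the ring A monophenol, and the base-free conditions leave C3 untouched.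

**Compound list**
1 | syringaldehyde | COc1cc(C=O)cc(OC)c1O | starting material
2 | 3,5-dimethoxy-4-[(triisopropylsilyl)oxy]benzaldehyde | COc1cc(C=O)cc(OC)c1O[Si](C(C)C)(C(C)C)C(C)C | intermediate
3 | {3,5-dimethoxy-4-[(triisopropylsilyl)oxy]phenyl}methanol | COc1cc(CO)cc(OC)c1O[Si](C(C)C)(C(C)C)C(C)C | intermediate
4 | [4-(bromomethyl)-2,6-dimethoxyphenoxy]triisopropylsilane | COc1cc(CBr)cc(OC)c1O[Si](C(C)C)(C(C)C)C(C)C | intermediate
5 | 2,3-dimethoxyphenol | COc1cccc(O)c1OC | starting material
6 | 2,3-dimethoxy-1,4-benzoquinone | COC1=C(OC)C(=O)C=CC1=O | intermediate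
7 | 2,3-dimethoxybenzene-1,4-diol | COc1c(O)ccc(O)c1OC | intermediate
8 | 1,4-bis(benzyloxy)-2,3-dimethoxybenzene | COc1c(OCc2ccccc2)ccc(OCc2ccccc2)c1OC | intermediate
9 | 1,4-bis(benzyloxy)-5-bromo-2,3-dimethoxybenzene | COc1c(OCc2ccccc2)cc(Br)c(OCc2ccccc2)c1OC | intermediate
10 | diethyl malonate | CCOC(=O)CC(=O)OCC | starting material
11 | diethyl 2-[2,5-bis(benzyloxy)-3,4-dimethoxyphenyl]malonate | CCOC(=O)C(C(=O)OCC)c1cc(OCc2ccccc2)c(OC)c(OC)c1OCc1ccccc1 | intermediate
12 | 2-[2,5-bis(benzyloxy)-3,4-dimethoxyphenyl]malonic acid | OC(=O)C(C(O)=O)c1cc(OCc2ccccc2)c(OC)c(OC)c1OCc1ccccc1 | intermediate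
13 | 2-[2,5-bis(benzyloxy)-3,4-dimethoxyphenyl]acetic acid | OC(=O)Cc1cc(OCc2ccccc2)c(OC)c(OC)c1OCc1ccccc1 | intermediate
14 | (S)-4-benzyloxazolidin-2-one | O=C1N[C@@H](Cc2ccccc2)CO1 | starting material
15 | 2-[2,5-bis(benzyloxy)-3,4-dimethoxyphenyl]acetic pivalic anhydride | CC(C)(C)C(=O)OC(=O)Cc1cc(OCc2ccccc2)c(OC)c(OC)c1OCc1ccccc1 | intermediate
16 | (S)-4-benzyl-3-{2-[2,5-bis(benzyloxy)-3,4-dimethoxyphenyl]acetyl}oxazolidin-2-one | COc1c(OCc2ccccc2)cc(CC(=O)N2[C@@H](Cc3ccccc3)COC2=O)c(OCc2ccccc2)c1OC | intermediate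
17 | (S)-4-benzyl-3-{(S)-2-[2,5-bis(benzyloxy)-3,4-dimethoxyphenyl]-3-[3,5-dimethoxy-4-(triisopropylsilyloxy)phenyl]propanoyl}oxazolidin-2-one | COc1c(OCc2ccccc2)cc([C@H](Cc2cc(OC)c(O[Si](C(C)C)(C(C)C)C(C)C)c(OC)c2)C(=O)N2[C@@H](Cc3ccccc3)COC2=O)c(OCc2ccccc2)c1OC | intermediate
18 | (S)-2-[2,5-bis(benzyloxy)-3,4-dimethoxyphenyl]-3-[3,5-dimethoxy-4-(triisopropylsilyloxy)phenyl]propan-1-ol | COc1c(OCc2ccccc2)cc([C@H](Cc2cc(OC)c(O[Si](C(C)C)(C(C)C)C(C)C)c(OC)c2)CO)c(OCc2ccccc2)c1OC | intermediate
19 | (S)-2-[2,5-bis(benzyloxy)-3,4-dimethoxyphenyl]-3-[3,5-dimethoxy-4-(triisopropylsilyloxy)phenyl]propyl acetate | COc1c(OCc2ccccc2)cc([C@H](Cc2cc(OC)c(O[Si](C(C)C)(C(C)C)C(C)C)c(OC)c2)COC(C)=O)c(OCc2ccccc2)c1OC | intermediate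
20 | (S)-2-[2,5-bis(benzyloxy)-3,4-dimethoxyphenyl]-3-(4-hydroxy-3,5-dimethoxyphenyl)propyl acetate (key-step precursor) | COc1c(OCc2ccccc2)cc([C@H](Cc2cc(OC)c(O)c(OC)c2)COC(C)=O)c(OCc2ccccc2)c1OC | intermediate
21 | (S)-2-[2,5-bis(benzyloxy)-3,4-dimethoxyphenyl]-3-(3,3,5-trimethoxy-4-oxocyclohexa-1,5-dien-1-yl)propyl acetate | COc1c(OCc2ccccc2)cc([C@H](CC2=CC(OC)(OC)C(=O)C(OC)=C2)COC(C)=O)c(OCc2ccccc2)c1OC | intermediate
22 | 4-{(S)-2-[2,5-bis(benzyloxy)-3,4-dimethoxyphenyl]-3-hydroxypropyl}-2,6,6-trimethoxycyclohexa-2,4-dien-1-one | COc1c(OCc2ccccc2)cc([C@H](CC2=CC(OC)(OC)C(=O)C(OC)=C2)CO)c(OCc2ccccc2)c1OC | intermediate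
23 | (3S)-3-[2,5-bis(benzyloxy)-3,4-dimethoxyphenyl]-6,8,8-trimethoxy-3,4,4a,8a-tetrahydro-2H-chromen-7(8H)-one (transient C4a and C8a centres left open) | COc1c(OCc2ccccc2)cc([C@H]2COC3C(C2)C=C(OC)C(=O)C3(OC)OC)c(OCc2ccccc2)c1OC | intermediate
24 | (S)-3-[2,5-bis(benzyloxy)-3,4-dimethoxyphenyl]-6,8-dimethoxychroman-7-ol (key-step product) | COc1c(OCc2ccccc2)cc([C@H]2COc3c(cc(OC)c(O)c3OC)C2)c(OCc2ccccc2)c1OC | intermediate
25 | 2,3-dimethoxy-5-[(S)-7-hydroxy-6,8-dimethoxychroman-3-yl]benzene-1,4-diol | COc1c(O)cc([C@H]2COc3c(cc(OC)c(O)c3OC)C2)c(O)c1OC | intermediate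
26 | 5-[(S)-7-hydroxy-6,8-dimethoxychroman-3-yl]-2,3-dimethoxy-1,4-benzoquinone | COC1=C(OC)C(=O)C([C@H]2COc3c(cc(OC)c(O)c3OC)C2)=CC1=O | target

**Step count**
Total: 15 steps. Longest linear sequence: 12 steps (steps 4 to 15, from 2,3-dimethoxyphenol).

**Steps most likely to fail**

Step 14. Several processes can divert material:
- Diels–Alder dimerisation of the quinone monoketal before the alkoxide is released.
- Loss of a benzylic proton from the oxidised ring to a quinone methide, followed by solvent capture at the benzylic carbon.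
- Competing intermolecular conjugate addition of methanol.
- Acid-induced return to the phenoxonium ion, followed by spiro-etherification at the para carbon once the alcohol is free.

Fallback (sets out from 1 and 16, returns at 24): the O1–C8a bond is made by metal-catalysed aryl etherification instead of dearomatisation. Bromination of 1 (Br2, NaOAc, AcOH) gives 2-bromo-4-hydroxy-3,5-dimethoxybenzaldehyde F1. Silylation (TIPSCl, imidazole, DMF) gives 2-bromo-3,5-dimethoxy-4-[(triisopropylsilyl)oxy]benzaldehyde F2. NaBH4 gives the bromo benzyl alcohol F3, and CBr4/PPh3 gives the bromo benzyl bromide F4. Alkylation of the sodium enolate of 16 with F4 under the conditions of step 10 gives the bromo imide F5, and LiBH4 gives the bromo alcohol F6. Intramolecular C–O coupling (Pd(OAc)2, 2-(di-tert-butylphosphino)-1,1'-binaphthyl, Cs2CO3, toluene, 80 °C) closes the pyran to the silyl-protected chroman F7, and n-Bu4NF gives 24.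

Step 10. The stabilised, ortho-substituted arylacetyl enolate may alkylate slowly, and the acidic α-aryl centre may epimerise during reaction or quench, which would erode the diastereomer purity.

Fallback (sets out from 13 and 2, returns at 18): the stereocentre is set by asymmetric hydrogenation instead of auxiliary alkylation. Perkin condensation of 13 with 2 (Ac2O, Et3N, 110 °C) gives the (E)-diarylacrylic acid F8. Hydrogenation with [Ir(cod)(SIPHOX)]B[3,5-(CF3)2C6H3]4 (H2, Et3N, MeOH), using the ligand antipode that delivers the S acid, gives the (S)-diarylpropanoic acid F9. BH3·THF then reduces F9 to 18.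

Step 7. Oxidative addition to the very electron-rich bromide may be slow, so protodebromination or catalyst death may outrun the enolate coupling.

Fallback (sets out from 8, returns at 13): the side chain is built by electrophilic formylation and one-carbon homologation instead of cross-coupling. Vilsmeier–Haack formylation of 8 (POCl3, DMF, 70 °C) gives 2,5-bis(benzyloxy)-3,4-dimethoxybenzaldehyde F10. Van Leusen reductive cyanation (TosMIC, t-BuOK, DME, −30 °C; then MeOH, reflux) gives the arylacetonitrile F11. Hydrolysis (KOH, ethylene glycol/H2O, 120 °C) then gives 13.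

**Further compounds**
F1 | step 14 | 2-bromo-4-hydroxy-3,5-dimethoxybenzaldehyde | COc1cc(C=O)c(Br)c(OC)c1O
F2 | step 14 | 2-bromo-3,5-dimethoxy-4-[(triisopropylsilyl)oxy]benzaldehyde | COc1cc(C=O)c(Br)c(OC)c1O[Si](C(C)C)(C(C)C)C(C)C
F3 | step 14 | {2-bromo-3,5-dimethoxy-4-[(triisopropylsilyl)oxy]phenyl}methanol | COc1cc(CO)c(Br)c(OC)c1O[Si](C(C)C)(C(C)C)C(C)C
F4 | step 14 | [3-bromo-4-(bromomethyl)-2,6-dimethoxyphenoxy]triisopropylsilane | COc1cc(CBr)c(Br)c(OC)c1O[Si](C(C)C)(C(C)C)C(C)C
F5 | step 14 | (S)-4-benzyl-3-{(S)-2-[2,5-bis(benzyloxy)-3,4-dimethoxyphenyl]-3-[2-bromo-3,5-dimethoxy-4-(triisopropylsilyloxy)phenyl]propanoyl}oxazolidin-2-one | COc1c(OCc2ccccc2)cc([C@H](Cc2cc(OC)c(O[Si](C(C)C)(C(C)C)C(C)C)c(OC)c2Br)C(=O)N2[C@@H](Cc3ccccc3)COC2=O)c(OCc2ccccc2)c1OC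
F6 | step 14 | (S)-2-[2,5-bis(benzyloxy)-3,4-dimethoxyphenyl]-3-[2-bromo-3,5-dimethoxy-4-(triisopropylsilyloxy)phenyl]propan-1-ol | COc1c(OCc2ccccc2)cc([C@H](Cc2cc(OC)c(O[Si](C(C)C)(C(C)C)C(C)C)c(OC)c2Br)CO)c(OCc2ccccc2)c1OC
F7 | step 14 | {[(S)-3-[2,5-bis(benzyloxy)-3,4-dimethoxyphenyl]-6,8-dimethoxychroman-7-yl]oxy}triisopropylsilane | COc1c(OCc2ccccc2)cc([C@H]2COc3c(cc(OC)c(O[Si](C(C)C)(C(C)C)C(C)C)c3OC)C2)c(OCc2ccccc2)c1OC
F8 | step 10 | (E)-2-[2,5-bis(benzyloxy)-3,4-dimethoxyphenyl]-3-[3,5-dimethoxy-4-(triisopropylsilyloxy)phenyl]acrylic acid | OC(=O)/C(=C/c1cc(OC)c(O[Si](C(C)C)(C(C)C)C(C)C)c(OC)c1)c1cc(OCc2ccccc2)c(OC)c(OC)c1OCc1ccccc1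
F9 | step 10 | (S)-2-[2,5-bis(benzyloxy)-3,4-dimethoxyphenyl]-3-[3,5-dimethoxy-4-(triisopropylsilyloxy)phenyl]propanoic acid | COc1c(OCc2ccccc2)cc([C@H](Cc2cc(OC)c(O[Si](C(C)C)(C(C)C)C(C)C)c(OC)c2)C(O)=O)c(OCc2ccccc2)c1OC
F10 | step 7 | 2,5-bis(benzyloxy)-3,4-dimethoxybenzaldehyde | COc1c(OCc2ccccc2)cc(C=O)c(OCc2ccccc2)c1OC
F11 | step 7 | 2-[2,5-bis(benzyloxy)-3,4-dimethoxyphenyl]acetonitrile | COc1c(OCc2ccccc2)cc(CC#N)c(OCc2ccccc2)c1OC
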